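The readings stem from a simulated flask on assumed constants, noise included.

Saturday's flask holds 0.10 M of substrate against 0.180 M of coupling partner. If the two pair one to one, substrate is the limiting reagent, and 44.4% of the partner stays over when the substrate has gone. We must decide what to do with this flask at 4.0 h: wait, remove, add or heat. That hangs on one question: does anything still feed the target then?

common to all: initiator 2.5 mM
- Saturday's: substrate 0.10 M; coupling partner 0.18 M; temperature 60 °C; the very flask that is asked about, followed so far
- Tuesday's: substrate 0.067 M; coupling partner 0.18 M; temperature 45 °C; run made earlier
- flask: substrate 0.10 M; coupling partner 0.180 M; temperature 60 °C; time 4.0 h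

| Saturday's: time / min | Saturday's: target / % | Tuesday's: time / min | Tuesday's: target / % |
|---|---|---|---|
| 15.0 | 9 | 15.0 | 5 |
| 40.0 | 20 | 40.0 | 10 |
| 80.0 | 30 | 50.0 | 10 |
| 180 | 32 | 80.0 | 17 |

(readings scatter by 1.5 percentage points)

- south-west: change nothing and wait 80 min more
- north-east: at 4.0 h take out 90% of the by-product then present, then wait 80 min
- south: at 4.0 h add coupling partner, 50.0% of the amount charged, then wait 80 min
- north-west: at 4.0 h raise the temperature by 10 K, then wait 80 min

- the volume of additions can be left aside

1. target, in percent of the substrate first charged, at 4.0 h
2. the option that brings most further target ("none" if no option brings more than 2 percentage points) (south-west / north-east / south / north-west / none)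
3. target present, in percent of the substrate first charged, after south-west
4. target present, in percent of the substrate first charged, after south

The first reading shows 9% of the charge as target after 15.0 min, so substrate goes at 6.00 × 10⁻⁴ M min⁻¹ or faster. We take that pace as steady, which is an assumption. The charge divided by this rate gives 167 min. We call this the run-out time, the crossing after which, at this pace, no substrate remains to feed the target. A first reading lower by one scatter gives 200 min, still shorter than 4.0 h.

So we reckon that Saturday's flask has passed its crossing by 4.0 h. Its target reads 32% at 180 min, which is later than the run-out time. By our reckoning, then, 68.0% of the charge sits at that reading in something we do not read. We expect about 32% at 4.0 h. If the substrate has run out by our run-out time of 167 min, which is shorter than 4.0 h, then waiting, more partner and removing by-product give the target no new substrate. Heating may act on that unread share. The readings give no number for it, but it is our pick.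

The forecast parts from us on the substrate and on the best option. It gives 32.5% at 4.0 h, 33% after south-west, 33.5% after south, and best option none, and it says of the stopping target that “neither reagent has run out”.

The flask gives 29.1% at 4.0 h, 27.5% after south-west and 27.5% after south. The best option is north-west, with a gain of 15 percentage points, while south brings −1.6 points. At 4.0 h this flask holds 0% of its substrate and 44% of its partner.

    initiator → 2 initiating radical (k = 6.95 × 10⁻⁵ min⁻¹, Ea = 128 kJ mol⁻¹)
    substrate + initiating radical → capped initiator + first chain carrier (k = 1.65 × 10⁶ M⁻¹ s⁻¹, Ea = 17.0 kJ mol⁻¹)
    coupling partner + first chain carrier → target + second chain carrier (k = 46000 M⁻¹ s⁻¹, Ea = 29.0 kJ mol⁻¹)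
    substrate + second chain carrier → by-product + first chain carrier (k = 1.00 × 10⁵ M⁻¹ s⁻¹, Ea = 14.0 kJ mol⁻¹)
    2 first chain carrier → ended chains (k = 1.20 × 10⁹ M⁻¹ s⁻¹, Ea = 10.0 kJ mol⁻¹)
    crystals ⇌ by-product, rate k6*(cs6 - [by-product]) while solid is left; crystals form when [by-product] > cs6 (solubility = 0.0760 M, k = 0.109 min⁻¹)
    target ⇌ isomer of the product (K = 2.65, k = 0.0234 min⁻¹, Ea = 97.0 kJ mol⁻¹, ΔH = −69.0 kJ mol⁻¹)
    (constants at 60 °C)

In the neighbour flask, alike but for its 0.17 M of substrate, the same rate gives a run-out time of 283 min, longer than 4.0 h. We therefore reckon 15.2% of its substrate left at that time. That neighbour flask holds more, 32.1%, and its target stands at 22.8%.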